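**Plan**

1. Numbering of the target core (furo[3,4-c]furan): C1 (bears the 3-hydroxy-4,5-dimethoxyphenyl ring), O2, C3 (CH2), C3a, C4 (bears the 4-hydroxy-3-methoxyphenyl ring), O5, C6 (CH2), C6a; ring A = C1/O2/C3/C3a/C6a, ring B = C3a/C4/O5/C6/C6a.
2. Retrosynthesis: after the two O-benzyl groups, C3 is raised to a lactone carbonyl and the bicycle is cut at O2–C3, C3–C3a (CO) and O5–C4, giving an acyclic (E)-styryl 1,3-diol; this is cut at C1–C6a (aldol) and at the aryl–C4 bond (Heck).
3. Forward: Heck reaction and auxiliary loading give the chain C6–C6a–C3a=C4–aryl, the aldol adds C1, reduction frees O5–H, then one palladium-mediated carbonylative double cyclisation closes ring B (O5–C4) and ring A (C3a–C3, then O2–C3); the C3 carbonyl oxygen and the benzyl groups are then removed.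
4. Stereochemistry: C6a and C1 come from an Evans syn-aldol with the (S)-4-benzyl auxiliary; C4 from anti oxypalladation of the E alkene; C3a from the cis ring fusion that lactone closure onto the C1 hydroxyl enforces.
5. Enabling feature: in ring A the methylene C3 lies between O2 and C3a, so at the carbonyl level it can enter as CO between a C3a–Pd bond and the O2–H group; the electron-rich aryl group on C4 and the homoallylic position of O5 direct the first C–O bond of ring B to C4.

Key step: step 6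

Remark: the SMILES is read as the (1S,3aR,4S,6aR) isomer (cis ring fusion, both aryl groups on the convex face); compounds 1, 2, 4 and 7 are taken as purchasable.

**Route**

Step 1
Reactants: 1 1-(benzyloxy)-4-bromo-2-methoxybenzene; 2 but-3-enoic acid
Product: 3 (E)-4-[4-(benzyloxy)-3-methoxyphenyl]but-3-enoic acid
Conditions: Pd(OAc)2 (3 mol %), P(o-tol)3 (6 mol %), Et3N, MeCN, 85 °C
Reagents that add atoms: none
Why: Mizoroki–Heck reaction, in which the aryl–Pd species adds to the terminal alkene carbon and syn β-hydride elimination towards the benzylic side should give the aryl-conjugated E alkene, the carboxylic acid being tolerated as its ammonium salt.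

Step 2
Reactants: 3 (E)-4-[4-(benzyloxy)-3-methoxyphenyl]but-3-enoic acid; 4 (S)-4-benzyl-1,3-oxazolidin-2-one
Product: 6 (S)-4-benzyl-3-[(E)-4-[4-(benzyloxy)-3-methoxyphenyl]but-3-enoyl]-1,3-oxazolidin-2-one, via mixed pivalic anhydride 5 (not isolated)
Conditions: t-BuCOCl, Et3N, THF, −20 °C; then 4, LiCl, −20 °C to 20 °C
Reagents that add atoms: none
Why: N-acylation of the oxazolidinone through the mixed pivalic anhydride (LiCl/Et3N variant), in which the unhindered acyl group is transferred and the β,γ-alkene should stay in place.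

Step 3
Reactants: 7 3-hydroxy-4,5-dimethoxybenzaldehyde
Product: 8 3-(benzyloxy)-4,5-dimethoxybenzaldehyde
Conditions: BnBr, K2CO3, DMF, 20 °C
Reagents that add atoms: benzyl bromide, BrCc1ccccc1
Why: Williamson ether synthesis on the phenoxide, to which the aldehyde is inert.

Step 4
Reactants: 6 (S)-4-benzyl-3-[(E)-4-[4-(benzyloxy)-3-methoxyphenyl]but-3-enoyl]-1,3-oxazolidin-2-one; 8 3-(benzyloxy)-4,5-dimethoxybenzaldehyde
Product: 10 (S)-4-benzyl-3-[(2S,3S)-3-[3-(benzyloxy)-4,5-dimethoxyphenyl]-2-[(E)-2-[4-(benzyloxy)-3-methoxyphenyl]ethenyl]-3-hydroxypropanoyl]-1,3-oxazolidin-2-one, via dibutylboron Z-enolate 9 (not isolated)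
Conditions: n-Bu2BOTf, i-Pr2NEt, CH2Cl2, −78 °C to 0 °C; then 8, −78 °C to 0 °C; then H2O2, MeOH, pH 7 buffer, 0 °C
Reagents that add atoms: none
Why: Evans syn-aldol reaction, in which the Z boron dienolate should react at its α-carbon through a closed chair transition state on the face away from the benzyl group of the (S)-auxiliary, setting C6a and C1 of the target (2S,3S in the adduct, syn) and leaving the E styrene untouched.

Step 5
Reactants: 10 (S)-4-benzyl-3-[(2S,3S)-3-[3-(benzyloxy)-4,5-dimethoxyphenyl]-2-[(E)-2-[4-(benzyloxy)-3-methoxyphenyl]ethenyl]-3-hydroxypropanoyl]-1,3-oxazolidin-2-one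
Product: 11 (1S,2R)-1-[3-(benzyloxy)-4,5-dimethoxyphenyl]-2-[(E)-2-[4-(benzyloxy)-3-methoxyphenyl]ethenyl]propane-1,3-diol
Conditions: LiBH4, MeOH (2 equiv), THF, 0 °C
Reagents that add atoms: none
Why: Reductive removal of the auxiliary with LiBH4 (imide to primary alcohol) should leave the styrene, the benzyl ethers and both stereocentres untouched and release the oxazolidinone for reuse.

Step 6
Reactants: 11 (1S,2R)-1-[3-(benzyloxy)-4,5-dimethoxyphenyl]-2-[(E)-2-[4-(benzyloxy)-3-methoxyphenyl]ethenyl]propane-1,3-diol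
Product: 12 (3S,3aR,6S,6aS)-3-[3-(benzyloxy)-4,5-dimethoxyphenyl]-6-[4-(benzyloxy)-3-methoxyphenyl]tetrahydro-1H,3H-furo[3,4-c]furan-1-one (the lactone carbonyl is C3 of the target)
Conditions: PdCl2 (10 mol %), CuCl2 (3 equiv), NaOAc (3 equiv), CO (1 atm), AcOH, 20 °C
Reagents that add atoms: carbon monoxide, [C-]#[O+]
Why: Proposed new method: divalent palladium held by the C1 hydroxyl binds the E styrene, the primary hydroxyl (O5) adds anti to the metal at the benzylic carbon C4 (Markovnikov sense, reinforced by the 4-benzyloxy-3-methoxyphenyl group), CO inserts into the resulting C3a–Pd bond, and the C1 hydroxyl (O2) captures the acyl–Pd carbon C3, after which zerovalent palladium is reoxidised by CuCl2. The closest known reaction type is the PdCl2/CuCl2-catalysed intramolecular oxycarbonylation of alkene diols to cis-fused bicyclic tetrahydrofuran lactones, which uses 5-exo oxypalladation; the endo mode onto a styrene and the furo[3,4-c] connectivity are the untested part. Ring B closes by 5-endo-trig attack of O5 on the Pd-activated alkene, and ring A by 5-exo-trig acyl substitution of O2 on the acyl–Pd carbon C3, the bond that completes the bicycle. C4 is set by anti addition across the E alkene (aryl trans to the C3a–Pd bond and hence to C3), and C3a by the five-membered O2–Pd–C3a chelate together with the fact that only an acyl group cis to the C1 carbinol can lactonise, so both follow from C6a and C1. The step needs O5 and not O2 to add to the alkene (O2 could only form an oxetane), CO insertion to outrun β-hydride elimination (CO atmosphere, chelated alkyl–Pd), and oxypalladation to outrun alkoxycarbonylation of the primary hydroxyl (acetic acid/NaOAc buffer).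

Step 7
Reactants: 12 (3S,3aR,6S,6aS)-3-[3-(benzyloxy)-4,5-dimethoxyphenyl]-6-[4-(benzyloxy)-3-methoxyphenyl]tetrahydro-1H,3H-furo[3,4-c]furan-1-one
Product: 14 (1S,3aR,4S,6aR)-1-[3-(benzyloxy)-4,5-dimethoxyphenyl]-4-[4-(benzyloxy)-3-methoxyphenyl]tetrahydro-1H,3H-furo[3,4-c]furan, via lactol 13 (not isolated)
Conditions: i-Bu2AlH (1.1 equiv), CH2Cl2, −78 °C; then Et3SiH, BF3·OEt2, −78 °C to −40 °C
Reagents that add atoms: none
Why: Partial reduction of the γ-lactone to the lactol followed by ionic hydrogenation (BF3-promoted oxocarbenium formation at C3 and hydride delivery from Et3SiH) should remove the carbonyl oxygen without opening ring A, forming no stereocentre, with the low temperature meant to keep the benzylic C–O bonds from ionising.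

Step 8
Reactants: 14 (1S,3aR,4S,6aR)-1-[3-(benzyloxy)-4,5-dimethoxyphenyl]-4-[4-(benzyloxy)-3-methoxyphenyl]tetrahydro-1H,3H-furo[3,4-c]furan
Product: 15 5-[(1S,3aR,4S,6aR)-4-(4-hydroxy-3-methoxyphenyl)tetrahydro-1H,3H-furo[3,4-c]furan-1-yl]-2,3-dimethoxyphenol
Conditions: H2 (1 atm), 10 % Pd/C, EtOAc, 20 °C
Reagents that add atoms: none
Why: Hydrogenolysis of the two aryl benzyl ethers over Pd/C should be faster than cleavage of the more hindered dialkyl benzylic C–O bonds of the bicycle when run in ethyl acetate at atmospheric pressure and stopped at full conversion.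

**Compound list**

1 | 1-(benzyloxy)-4-bromo-2-methoxybenzene | COc1cc(Br)ccc1OCc1ccccc1 | starting material
2 | but-3-enoic acid | C=CCC(=O)O | starting material
3 | (E)-4-[4-(benzyloxy)-3-methoxyphenyl]but-3-enoic acid | COc1cc(/C=C/CC(=O)O)ccc1OCc1ccccc1 | intermediate
4 | (S)-4-benzyl-1,3-oxazolidin-2-one | O=C1N[C@@H](Cc2ccccc2)CO1 | starting material
5 | (E)-4-[4-(benzyloxy)-3-methoxyphenyl]but-3-enoic pivalic anhydride | COc1cc(/C=C/CC(=O)OC(=O)C(C)(C)C)ccc1OCc1ccccc1 | intermediate
6 | (S)-4-benzyl-3-[(E)-4-[4-(benzyloxy)-3-methoxyphenyl]but-3-enoyl]-1,3-oxazolidin-2-one | COc1cc(/C=C/CC(=O)N2[C@@H](Cc3ccccc3)COC2=O)ccc1OCc1ccccc1 | intermediate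
7 | 3-hydroxy-4,5-dimethoxybenzaldehyde | COc1cc(C=O)cc(O)c1OC | starting material
8 | 3-(benzyloxy)-4,5-dimethoxybenzaldehyde | COc1cc(C=O)cc(OCc2ccccc2)c1OC | intermediate
9 | dibutylboron Z-enolate of 6 | CCCCB(CCCC)O/C(=C\C=C\c1ccc(OCc2ccccc2)c(OC)c1)N1[C@@H](Cc2ccccc2)COC1=O | intermediate
10 | (S)-4-benzyl-3-[(2S,3S)-3-[3-(benzyloxy)-4,5-dimethoxyphenyl]-2-[(E)-2-[4-(benzyloxy)-3-methoxyphenyl]ethenyl]-3-hydroxypropanoyl]-1,3-oxazolidin-2-one | O=C(N1[C@@H](Cc2ccccc2)COC1=O)[C@@H](/C=C/c1ccc(OCc2ccccc2)c(OC)c1)[C@H](O)c1cc(OC)c(OC)c(OCc2ccccc2)c1 | intermediate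
11 | (1S,2R)-1-[3-(benzyloxy)-4,5-dimethoxyphenyl]-2-[(E)-2-[4-(benzyloxy)-3-methoxyphenyl]ethenyl]propane-1,3-diol | OC[C@@H](/C=C/c1ccc(OCc2ccccc2)c(OC)c1)[C@H](O)c1cc(OC)c(OC)c(OCc2ccccc2)c1 | intermediate
12 | (3S,3aR,6S,6aS)-3-[3-(benzyloxy)-4,5-dimethoxyphenyl]-6-[4-(benzyloxy)-3-methoxyphenyl]tetrahydro-1H,3H-furo[3,4-c]furan-1-one | COc1cc([C@H]2OC[C@H]3[C@@H]2C(=O)O[C@@H]3c2cc(OCc4ccccc4)c(OC)c(OC)c2)ccc1OCc1ccccc1 | intermediate
13 | (3S,3aR,6S,6aS)-3-[3-(benzyloxy)-4,5-dimethoxyphenyl]-6-[4-(benzyloxy)-3-methoxyphenyl]tetrahydro-1H,3H-furo[3,4-c]furan-1-ol (lactol, both C1 epimers, formed as its aluminium alkoxide) | COc1cc([C@H]2OC[C@H]3[C@@H]2C(O)O[C@@H]3c2cc(OCc4ccccc4)c(OC)c(OC)c2)ccc1OCc1ccccc1 | intermediate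
14 | (1S,3aR,4S,6aR)-1-[3-(benzyloxy)-4,5-dimethoxyphenyl]-4-[4-(benzyloxy)-3-methoxyphenyl]tetrahydro-1H,3H-furo[3,4-c]furan | COc1cc([C@H]2OC[C@H]3[C@@H]2CO[C@@H]3c2cc(OCc4ccccc4)c(OC)c(OC)c2)ccc1OCc1ccccc1 | intermediate
15 | 5-[(1S,3aR,4S,6aR)-4-(4-hydroxy-3-methoxyphenyl)tetrahydro-1H,3H-furo[3,4-c]furan-1-yl]-2,3-dimethoxyphenol | COc1cc([C@H]2OC[C@H]3[C@@H]2CO[C@@H]3c2cc(O)c(OC)c(OC)c2)ccc1O | target

**Step count and risks**

Total step count: 8. Longest linear sequence: 7 steps (steps 1, 2, 4, 5, 6, 7 and 8).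

Steps most likely to fail:

For step 6, which carries the label "Proposed new method:", the endo oxypalladation may lose to Wacker-type oxidation of the styrene or to β-hydride elimination from the C3a–Pd intermediate. Carbonylation may also start at the primary hydroxyl and lead to a constitutional isomer.

For step 7, BF3 may ionise the electron-rich benzylic C4–O5 or C1–O2 bonds, which would cause epimerisation at C4 or ring opening, and the lactol may be over-reduced to the open diol. The fallback sets out from 12. LiAlH4 in THF at 0 °C would open the lactone to (S)-[3-(benzyloxy)-4,5-dimethoxyphenyl]{(3R,4R,5S)-5-[4-(benzyloxy)-3-methoxyphenyl]-4-(hydroxymethyl)tetrahydrofuran-3-yl}methanol F1. Selective tosylation of the primary hydroxyl (TsCl, pyridine, 0 °C to 20 °C) and 5-exo-tet displacement by the C1 hydroxyl oxygen (retention at C1) would re-form the O2–C3 bond without any Lewis acid and come back at 14.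

For step 8, hydrogenolysis may go on after loss of the benzyl groups and cleave the benzylic C–O bonds of the two rings. The fallback sets out from 14. Pd(OAc)2-catalysed benzyl transfer to Et3SiH (Et3N, CH2Cl2, 20 °C), a method selective for aryl benzyl ethers over alkyl benzylic ethers, would give triethyl{5-[(1S,3aR,4S,6aR)-4-{3-methoxy-4-[(triethylsilyl)oxy]phenyl}tetrahydro-1H,3H-furo[3,4-c]furan-1-yl]-2,3-dimethoxyphenoxy}silane F2. Bu4NF buffered with AcOH in THF at 0 °C would then free both phenols and come back at 15.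

Further compounds
F1 | step 7 | (S)-[3-(benzyloxy)-4,5-dimethoxyphenyl]{(3R,4R,5S)-5-[4-(benzyloxy)-3-methoxyphenyl]-4-(hydroxymethyl)tetrahydrofuran-3-yl}methanol | COc1cc([C@H]2OC[C@@H]([C@@H]2CO)[C@H](O)c2cc(OCc3ccccc3)c(OC)c(OC)c2)ccc1OCc1ccccc1
F2 | step 8 | triethyl{5-[(1S,3aR,4S,6aR)-4-{3-methoxy-4-[(triethylsilyl)oxy]phenyl}tetrahydro-1H,3H-furo[3,4-c]furan-1-yl]-2,3-dimethoxyphenoxy}silane | COc1cc([C@H]2OC[C@H]3[C@@H]2CO[C@@H]3c2cc(O[Si](CC)(CC)CC)c(OC)c(OC)c2)ccc1O[Si](CC)(CC)CC
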